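Amorphane (cadinane) numbering is used: ring A = C1–C6 with C4=C5, ring B = C1, C6–C10; β = face of H-1/H-6. Everything rests on a retro-Diels–Alder cut of ring A at C1–C2 and C5–C6. In one operation, a chiral titanium-BINOLate-catalysed cycloaddition of flat 2-methoxy-1,4-benzoquinone (all six ring B carbons) with 3-methyl-2-silyloxybutadiene (C2–C5, C15) closes ring A, sets the cis C1/C6 fusion in the absolute sense and places oxygen at C3 para to C6. It exploits the isoprenoid C2–C3(O)–C4(Me)–C5 bridge across the cis C1–C6 bond and the oxygenation at C8/C10. The remaining stereocentres (C3, C7, C8, C10) then arise by β-face reagent approach.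

Key step: step 2

Assumption: the titanium catalyst made from (R)-BINOL is taken to give the (4aS,8aR) adduct 4; if the sense of induction is the opposite, (S)-BINOL is used and nothing else changes.
Remark: C11–C13 is the acrylic acid unit on C7, C14 the methyl on C10, C15 the methyl on C4.

Step 1
Reactants: 1 3-methylbut-3-en-2-one
Product: 2 3-methyl-2-(triisopropylsilyloxy)buta-1,3-diene
Conditions: TIPSOTf, Et3N, Et2O, 0 °C
Reagents that add atoms: triisopropylsilyl trifluoromethanesulfonate CC(C)[Si](C(C)C)(C(C)C)OS(=O)(=O)C(F)(F)F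
Why: Soft enolisation and O-silylation of the methyl ketone, which has only one enolisable position, gives the 2-silyloxydiene.

Step 2
Reactants: 2 3-methyl-2-(triisopropylsilyloxy)buta-1,3-diene; 3 2-methoxy-1,4-benzoquinone
Product: 4 (4aS,8aR)-2-methoxy-7-methyl-6-(triisopropylsilyloxy)-4a,5,8,8a-tetrahydronaphthalene-1,4-dione (cis-fused; C7 and C10 ketones, C8 methoxy enol ether, C3 silyl enol ether)
Conditions: (R)-BINOL/TiCl2(OiPr)2 (20 mol %), 4 Å molecular sieves, toluene, −40 °C
Reagents that add atoms: none
Why: Asynchronous [4+2] cycloaddition in which the quinone, held on the chiral titanium centre through the C7 carbonyl and the C8 methoxy oxygen, is attacked by the silyl dienol ether; the closest known reaction type is the chiral titanium-BINOLate-catalysed Diels–Alder reaction of 2-alkoxybenzoquinones with oxygenated dienes. Ring A is closed by intermolecular annulation, both σ bonds (C1–C2 and C5–C6) forming suprafacially on the C1=C6 double bond, so the ring fusion must be cis. The two new stereocentres C1 and C6 are set together, their relative configuration by the cis dienophile and their absolute configuration by the quinone face that the BINOL ligand leaves open. The step needs site selectivity for the unsubstituted C1=C6 bond over the methoxylated C8=C9 bond, and regioselectivity so that the nucleophilic CH2 next to the silyloxy carbon bonds to C1 (β to the chelated C7 carbonyl), placing C3–O para to C6. Both are secured by the methoxy group, which deactivates the C10 carbonyl as a vinylogous ester and directs chelation to C7. Endo/exo selectivity does not arise because the diene has no terminal substituents.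

Step 3
Reactants: 4 cis-fused Diels–Alder adduct
Product: 5 7β-ethynyl-7α-hydroxy adduct (C10 vinylogous ester carbonyl, C8=C9 methoxy enol ether and C3=C4 silyl enol ether intact)
Conditions: HC≡CMgBr, THF, −78 °C; pH 7 buffer
Reagents that add atoms: ethynylmagnesium bromide C#C[Mg]Br
Why: 1,2-Addition of the acetylide to the more electrophilic C7 ketone (the C10 carbonyl is a deactivated vinylogous ester), assisted by magnesium chelation to the C8 methoxy group; attack anti to the C6–C5 bond should place the ethynyl group β, a configuration that is erased in step 6.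

Step 4
Reactants: 5 7β-ethynyl-7α-hydroxy adduct
Product: 7 7β-ethynyl-7α-hydroxy-10-methyl-9-en-8-one (ketol enone; C9=C10; C3 silyl enol ether), via tertiary allylic alcohol 6 (not isolated)
Conditions: MeLi (3.5 equiv), THF, −78 °C; then 0.5 M HCl, 0 °C
Reagents that add atoms: methyllithium [Li]C; water O
Why: Stork–Danheiser transposition: MeLi adds 1,2 to the vinylogous ester carbonyl C10, and acid ionises the tertiary allylic alcohol to an oxocarbenium ion that is hydrolysed at C8 with loss of methanol, giving the 10-methyl-9-en-8-one; the configuration created at C10 in 6 is erased.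

Step 5
Reactants: 7 ketol enone
Product: 8 9β,10β-epoxide of 7
Conditions: t-BuOOH, benzyltrimethylammonium hydroxide (cat.), THF, 0 °C
Reagents that add atoms: tert-butyl hydroperoxide CC(C)(C)OO
Why: Weitz–Scheffer epoxidation: the peroxide anion adds to the β-carbon C10 from the β face, anti to the pseudoaxial C1–C2 bond, which fixes the C10–O bond β.

Step 6
Reactants: 8 9β,10β-epoxy ketol
Product: 10 7α-ethynyl-10β-hydroxy-10α-methyl-8-ketone (H-7β), via dihydroxy ketone 9 (not isolated)
Conditions: SmI2 (5 equiv), THF/MeOH, −78 to −20 °C; then AcOH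
Reagents that add atoms: none
Why: Samarium diiodide cleaves both C–O bonds α to the C8 ketone (reductive opening of the α,β-epoxy ketone at C9, then reductive removal of the tertiary C7 hydroxyl) while the C10–O bond is kept, and the samarium enolate is protonated at C7 from the β face anti to the C6–C5 bond, which sets H-7β and the α-ethynyl group.

Step 7
Reactants: 10 β-hydroxy ketone
Product: 11 7α-ethynyl-8α,10β-diol (anti-1,3-diol; C3 silyl enol ether)
Conditions: Me4NBH(OAc)3, MeCN/AcOH, −30 °C
Reagents that add atoms: none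
Why: Evans–Saksena reduction: the axial 10β-hydroxyl binds the acetoxyborohydride and delivers hydride intramolecularly to the β face of the C8 ketone, giving the anti-1,3-diol with 8α-OH (H-8β).

Step 8
Reactants: 12 but-2-yne-1,4-diol
Product: 13 1,4-bis(tert-butyldiphenylsilyloxy)but-2-yne
Conditions: TBDPSCl, imidazole, DMF, rt
Reagents that add atoms: tert-butyl(chloro)diphenylsilane CC(C)(C)[Si](Cl)(c1ccccc1)c1ccccc1
Why: Standard silylation of both primary hydroxyls.

Step 9
Reactants: 13 1,4-bis(tert-butyldiphenylsilyloxy)but-2-yne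
Product: 14 (E)-4-(tert-butyldiphenylsilyloxy)-2-[(tert-butyldiphenylsilyloxy)methyl]but-2-enoic acid
Conditions: Ni(cod)2 (1 equiv), DBU, CO2 (1 atm), THF, 0 °C; then 1 M HCl
Reagents that add atoms: carbon dioxide O=C=O
Why: Oxidative cyclisation of the alkyne and CO2 on zerovalent nickel gives an oxanickelacyclopentenone, and protonolysis with retention amounts to syn hydrocarboxylation, so the two silyloxymethyl groups end up cis and the acid is E.

Step 10
Reactants: 11 7α-ethynyl-8α,10β-diol; 14 protected (E)-acid
Product: 15 8α-ester of 11 with acid 14 (10β-OH free; C3 silyl enol ether; 7α-ethynyl)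
Conditions: MNBA (2-methyl-6-nitrobenzoic anhydride), Et3N, DMAP, CH2Cl2, rt
Reagents that add atoms: none
Why: Shiina esterification acylates the secondary 8α-hydroxyl with retention, the tertiary 10-hydroxyl does not react, and the E geometry of the acid is unaffected.

Step 11
Reactants: 15 8α-ester with ring A silyl enol ether
Product: 16 ring A enone (C4=C5, C3 ketone) carrying the 7α-ethynyl group and the 8α-ester
Conditions: IBX, 4-methoxypyridine N-oxide, DMSO, rt
Reagents that add atoms: none
Why: IBX-mediated dehydrosilylation of the silyl enol ether (an alkyne-tolerant equivalent of the Saegusa oxidation) introduces the C4=C5 double bond in conjugation with the C3 ketone, hydrogen being lost from ring carbon C5 to give the endocyclic enone.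

Step 12
Reactants: 16 ring A enone with 7α-ethynyl group
Product: 17 2-(trimethylsilyl)ethyl ester of the C11–C13 acrylic acid (ring A enone; 8α-ester)
Conditions: Pd(OAc)2 (2 mol %), 2-PyPPh2, MsOH (cat.), CO (10 bar), Me3SiCH2CH2OH, CH2Cl2, 45 °C
Reagents that add atoms: carbon monoxide [C-]#[O+]; 2-(trimethylsilyl)ethanol C[Si](C)(C)CCO
Why: Branched-selective palladium-hydride alkoxycarbonylation of the terminal alkyne (2-pyridylphosphine ligand) places the carbonyl on the internal carbon C11 and gives the 2-substituted acrylate directly; O-8 is already acylated, so cyclocarbonylation to a lactone cannot intervene.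

Step 13
Reactants: 17 ring A enone with acrylate ester
Product: 18 3α-alcohol (allylic; C4=C5)
Conditions: NaBH4, CeCl3·7H2O, MeOH, −78 °C
Reagents that add atoms: none
Why: Luche reduction: 1,2-selective hydride delivery to the enone along the axial trajectory on the β face (the α face is shielded by ring B) should give the equatorial 3α-alcohol, and the two enoate esters are left untouched.

Step 14
Reactants: 18 3α-alcohol
Product: 19 3β-acetate
Conditions: PPh3, DIAD, AcOH, toluene, 0 °C to rt
Reagents that add atoms: acetic acid CC(=O)O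
Why: Mitsunobu reaction: displacement of the alkoxyphosphonium by acetate with inversion converts the 3α-alcohol into the 3β-acetate, the tertiary 10-hydroxyl being inert.

Step 15
Reactants: 19 fully protected 3β-acetate
Product: 20 target acid
Conditions: TBAF, AcOH (1:1), THF, 0 °C to rt
Reagents that add atoms: none
Why: Fluoride cleaves the two silyl ethers and the 2-(trimethylsilyl)ethyl ester (β-elimination to ethene and Me3SiF) in one operation, acetic acid buffering protecting the acetate and the enoate esters from base.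

Compound list
1 | 3-methylbut-3-en-2-one | CC(=O)C(C)=C | starting material
2 | 3-methyl-2-(triisopropylsilyloxy)buta-1,3-diene | C=C(O[Si](C(C)C)(C(C)C)C(C)C)C(C)=C | intermediate
3 | 2-methoxy-1,4-benzoquinone | COC1=CC(=O)C=CC1=O | starting material
4 | (4aS,8aR)-2-methoxy-7-methyl-6-(triisopropylsilyloxy)-4a,5,8,8a-tetrahydronaphthalene-1,4-dione (cis; H-1, H-6 β) | O=C1[C@@H]2CC(C)=C(O[Si](C(C)C)(C(C)C)C(C)C)C[C@@H]2C(=O)C=C1OC | intermediate
5 | 7β-ethynyl-7α-hydroxy adduct of 4 (C10 ketone, C8=C9 methoxy enol ether) | C#C[C@@]1(O)[C@@H]2CC(C)=C(O[Si](C(C)C)(C(C)C)C(C)C)C[C@@H]2C(=O)C=C1OC | intermediate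
6 | 10α-hydroxy-10β-methyl tertiary allylic alcohol (7β-ethynyl-7α-hydroxy; C8=C9 methoxy enol ether) | C#C[C@@]1(O)[C@@H]2CC(C)=C(O[Si](C(C)C)(C(C)C)C(C)C)C[C@@H]2[C@](C)(O)C=C1OC | intermediate (not isolated)
7 | 7β-ethynyl-7α-hydroxy-10-methyl-9-en-8-one (ketol enone) | C#C[C@@]1(O)[C@@H]2CC(C)=C(O[Si](C(C)C)(C(C)C)C(C)C)C[C@@H]2C(C)=CC1=O | intermediate
8 | 9β,10β-epoxide of 7 | C#C[C@@]1(O)[C@@H]2CC(C)=C(O[Si](C(C)C)(C(C)C)C(C)C)C[C@@H]2[C@@]3(C)O[C@H]3C1=O | intermediate
9 | 7β-ethynyl-7α,10β-dihydroxy-10α-methyl-8-ketone | C#C[C@@]1(O)[C@@H]2CC(C)=C(O[Si](C(C)C)(C(C)C)C(C)C)C[C@@H]2[C@@](C)(O)CC1=O | intermediate (not isolated)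
10 | 7α-ethynyl-10β-hydroxy-10α-methyl-8-ketone (H-7β) | C#C[C@@H]1[C@@H]2CC(C)=C(O[Si](C(C)C)(C(C)C)C(C)C)C[C@@H]2[C@@](C)(O)CC1=O | intermediate
11 | 7α-ethynyl-8α,10β-diol | C#C[C@@H]1[C@@H]2CC(C)=C(O[Si](C(C)C)(C(C)C)C(C)C)C[C@@H]2[C@@](C)(O)C[C@@H]1O | intermediate
12 | but-2-yne-1,4-diol | OCC#CCO | starting material
13 | 1,4-bis(tert-butyldiphenylsilyloxy)but-2-yne | CC(C)(C)[Si](OCC#CCO[Si](c1ccccc1)(c1ccccc1)C(C)(C)C)(c1ccccc1)c1ccccc1 | intermediate
14 | (E)-4-(tert-butyldiphenylsilyloxy)-2-[(tert-butyldiphenylsilyloxy)methyl]but-2-enoic acid | OC(=O)/C(=C/CO[Si](c1ccccc1)(c1ccccc1)C(C)(C)C)CO[Si](c1ccccc1)(c1ccccc1)C(C)(C)C | intermediate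
15 | 8α-ester of 11 with 14 (10β-OH free, C3 silyl enol ether, 7α-ethynyl) | C#C[C@@H]1[C@@H]2CC(C)=C(O[Si](C(C)C)(C(C)C)C(C)C)C[C@@H]2[C@@](C)(O)C[C@@H]1OC(=O)/C(=C/CO[Si](c1ccccc1)(c1ccccc1)C(C)(C)C)CO[Si](c1ccccc1)(c1ccccc1)C(C)(C)C | intermediate
16 | ring A 4-en-3-one with 7α-ethynyl and 8α-ester | C#C[C@@H]1[C@@H]2C=C(C)C(=O)C[C@@H]2[C@@](C)(O)C[C@@H]1OC(=O)/C(=C/CO[Si](c1ccccc1)(c1ccccc1)C(C)(C)C)CO[Si](c1ccccc1)(c1ccccc1)C(C)(C)C | intermediate
17 | 2-(trimethylsilyl)ethyl 11(13)-en-12-oate of the 4-en-3-one | C=C(C(=O)OCC[Si](C)(C)C)[C@@H]1[C@@H]2C=C(C)C(=O)C[C@@H]2[C@@](C)(O)C[C@@H]1OC(=O)/C(=C/CO[Si](c1ccccc1)(c1ccccc1)C(C)(C)C)CO[Si](c1ccccc1)(c1ccccc1)C(C)(C)C | intermediate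
18 | 3α-alcohol | C=C(C(=O)OCC[Si](C)(C)C)[C@@H]1[C@@H]2C=C(C)[C@H](O)C[C@@H]2[C@@](C)(O)C[C@@H]1OC(=O)/C(=C/CO[Si](c1ccccc1)(c1ccccc1)C(C)(C)C)CO[Si](c1ccccc1)(c1ccccc1)C(C)(C)C | intermediate
19 | 3β-acetate, fully protected | C=C(C(=O)OCC[Si](C)(C)C)[C@@H]1[C@@H]2C=C(C)[C@@H](OC(C)=O)C[C@@H]2[C@@](C)(O)C[C@@H]1OC(=O)/C(=C/CO[Si](c1ccccc1)(c1ccccc1)C(C)(C)C)CO[Si](c1ccccc1)(c1ccccc1)C(C)(C)C | intermediate
20 | 3β-acetoxy-10β-hydroxy-8α-[(E)-4-hydroxy-2-(hydroxymethyl)but-2-enoyloxy]-cis-cadina-4,11(13)-dien-12-oic acid (H-1, H-6, H-7, H-8 β; 14-CH3 α) | C=C(C(=O)O)[C@@H]1[C@@H]2C=C(C)[C@@H](OC(C)=O)C[C@@H]2[C@@](C)(O)C[C@@H]1OC(=O)/C(=C/CO)CO | target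

Total step count: 15. Longest linear sequence: 13 steps (steps 1–7 and 10–15); the side-chain acid takes 2 steps (8–9).

Steps most likely to fail

Step 6. Several processes can go wrong:
- incomplete cleavage of the free tertiary C7–O bond;
- protonation of the ynenolate at the alkyne terminus (allenyl ketone formation);
- retro-aldol opening of the β-alkoxy ketone;
- protonation of C7 from the α face.

The fallback sets out from 8 and comes back at 11. Compound 8 is treated with only 2.2 equiv of SmI2 at −90 °C so that reduction stops after epoxide opening, and dihydroxy ketone 9 is isolated. NaBH4 in MeOH at −40 °C (axial, β-face hydride) should give the 7β-ethynyl-7α,8α,10β-triol F1. Its cis-7,8-diol is closed with 1,1′-thiocarbonyldiimidazole (DMAP, toluene, 80 °C) to the cyclic 7,8-thionocarbonate F2. Bu3SnH/AIBN (toluene, 100 °C) fragments F2 to the more stable tertiary propargylic C7 radical (Barton–McCombie-type deoxygenation), which takes hydrogen on the β face. Aqueous work-up of the stannyl thiolcarbonate left on O-8 releases diol 11.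

Step 2. Enantio- or regiocontrol may erode through a competing uncatalysed or stepwise Mukaiyama–Michael pathway, silyl transfer to the quinone may occur, and the adduct may enolise to the hydroquinone. The fallback sets out from 2 and 3 and comes back at 5. Uncatalysed cycloaddition in toluene at room temperature, with the same regiochemistry governed by the C7 carbonyl, gives 4 as the racemate, that is together with its enantiomer ent-4 F3. Ethynylmagnesium bromide as in step 3 gives 5 together with ent-5 F4. The enantiomers are separated by preparative supercritical-fluid chromatography on a chiral stationary phase, and 5 rejoins the route at step 4.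

Step 14. Displacement may proceed with allylic transposition or retention through an allyl cation, or elimination to a diene may take over from clean inversion. The fallback sets out from 17 and comes back at 19. Reagent-controlled Corey–Bakshi–Shibata reduction of enone 17 with the (R)-2-methyl-oxazaborolidine catalyst and catecholborane (toluene, −78 °C) should override the substrate bias, the alkenyl flank acting as the large group, and give the 3β-alcohol F5 directly. F5 is acetylated with retention (Ac2O, pyridine, DMAP) to 19.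

Further compounds
F1 | step 6 | 7β-ethynyl-7α,8α,10β-triol (C3 silyl enol ether) | C#C[C@@]1(O)[C@@H]2CC(C)=C(O[Si](C(C)C)(C(C)C)C(C)C)C[C@@H]2[C@@](C)(O)C[C@@H]1O
F2 | step 6 | cyclic 7α,8α-thionocarbonate of F1 | C#C[C@@]1(OC(=S)O3)[C@@H]2CC(C)=C(O[Si](C(C)C)(C(C)C)C(C)C)C[C@@H]2[C@@](C)(O)C[C@@H]13
F3 | step 2 | ent-4, (4aR,8aS)-2-methoxy-7-methyl-6-(triisopropylsilyloxy)-4a,5,8,8a-tetrahydronaphthalene-1,4-dione | O=C1[C@H]2CC(C)=C(O[Si](C(C)C)(C(C)C)C(C)C)C[C@H]2C(=O)C=C1OC
F4 | step 2 | ent-5, enantiomer of the 7-ethynyl-7-hydroxy adduct | C#C[C@]1(O)[C@H]2CC(C)=C(O[Si](C(C)C)(C(C)C)C(C)C)C[C@H]2C(=O)C=C1OC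
F5 | step 14 | 3β-alcohol (C3 epimer of 18) | C=C(C(=O)OCC[Si](C)(C)C)[C@@H]1[C@@H]2C=C(C)[C@@H](O)C[C@@H]2[C@@](C)(O)C[C@@H]1OC(=O)/C(=C/CO[Si](c1ccccc1)(c1ccccc1)C(C)(C)C)CO[Si](c1ccccc1)(c1ccccc1)C(C)(C)C
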